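**Retrosynthetic overview**
1. The target is 5-hydroxy-2-pentadecyl-4H-chromen-4-one; the benzene ring is bought and only the 4-pyranone ring is built.
2. Last disconnection: the O1–C2 bond together with the C2=C3 unsaturation, leading back to the open-chain saturated ketone 1-(2,6-dihydroxyphenyl)octadecan-1-one. In the forward sense this is an oxidative C–O ring closure at the unactivated β-carbon.
3. Earlier disconnection: the Cα–Cβ bond of that ketone, leading back to 2',6'-dihydroxyacetophenone (as its trianion) and 1-iodohexadecane.
4. Ring order: the benzene ring comes from the starting material; the pyranone ring is closed last by C–O bond formation. Both phenols stay unprotected throughout.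

Assumption: the target has no stereocentre, so "single enantiomer" needs no stereocontrol; the only stereocentre met on the way (C2 of the transient chromanone 6) is racemic and is erased in the same flask.

**Route**

Step 1
Reactants: 1 2',6'-dihydroxyacetophenone [1-(2,6-dihydroxyphenyl)ethan-1-one]; 2 1-iodohexadecane
Product: 4 1-(2,6-dihydroxyphenyl)octadecan-1-one, via trilithium trianion 3 (not isolated)
Conditions: 1 (1.25 equiv), LDA (3.9 equiv), THF/DMPU (5:1), −78 → 0 °C, 1 h; then 2 (1.0 equiv), 0 °C → rt, 16 h; 1 M HCl work-up
Reagents that add atoms: none
Why: In the polylithiated ketone the terminal enolate carbon is the most nucleophilic site (lithium phenoxides are poor SN2 partners in THF), so the primary iodide alkylates once at carbon – an enolate SN2 C-alkylation of a polyanion of an o-hydroxyaryl methyl ketone; no stereocentre is formed.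

Step 2
Reactants: 4 1-(2,6-dihydroxyphenyl)octadecan-1-one
Product: 7 5-hydroxy-2-pentadecyl-4H-chromen-4-one, via open-chain enone 5 (not isolated), via racemic chromanone 6 (not isolated)
Conditions: Pd(TFA)2 (10 mol%), 4,5-diazafluoren-9-one (12 mol%), O2 (1 atm), DMSO/PhCl (1:1), 100 °C, 24 h
Reagents that add atoms: none
Why: Proposed new method: a Pd(II)/O2 tandem dehydrogenative oxa-cyclisation of a β-alkyl 2-hydroxyaryl ketone, which to my knowledge has been shown only for β-aryl (dihydrochalcone) substrates – trifluoroacetate-assisted α-palladation of 4 gives a Pd enolate whose β-hydride elimination forms the (E)-enone 5, an ortho-phenol then adds 6-endo to the β-carbon (oxa-Michael or Wacker-type oxypalladation) and so makes the O1–C2 bond of chromanone 6 before the double bond can walk down the chain, and a second enolate/β-hydride elimination across C2–C3 gives the pyranone while O2 reoxidises Pd(0) after each turnover; the closest known reaction types are the Pd(II)/O2 oxidative cyclisation of 2'-hydroxydihydrochalcones to flavones and the aerobic Pd-catalysed α,β-dehydrogenation of ketones and chromanones; the C2 stereocentre of 6 is transient and ends as sp2, and the remaining phenol stays hydrogen-bonded to C4=O as the 5-OH.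

**Compound list**
1 | 2',6'-dihydroxyacetophenone [1-(2,6-dihydroxyphenyl)ethan-1-one] | CC(=O)c1c(O)cccc1O | starting material
2 | 1-iodohexadecane | CCCCCCCCCCCCCCCCI | starting material
3 | trilithium trianion of 1 (lithium enolate and two lithium phenoxides; not isolated) | [Li+].[Li+].[Li+].C=C([O-])c1c([O-])cccc1[O-] | intermediate
4 | 1-(2,6-dihydroxyphenyl)octadecan-1-one | CCCCCCCCCCCCCCCCCC(=O)c1c(O)cccc1O | intermediate
5 | (E)-1-(2,6-dihydroxyphenyl)octadec-2-en-1-one (open-chain enone; not isolated) | CCCCCCCCCCCCCCC/C=C/C(=O)c1c(O)cccc1O | intermediate
6 | racemic 5-hydroxy-2-pentadecylchroman-4-one (not isolated) | CCCCCCCCCCCCCCCC1CC(=O)c2c(O)cccc2O1 | intermediate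
7 | 5-hydroxy-2-pentadecyl-4H-chromen-4-one | CCCCCCCCCCCCCCCc1cc(=O)c2c(O)cccc2o1 | target

**Totals and risks**
Total step count: 2. Longest linear sequence: 2 steps (1 → 4 → 7).

The route has only two steps, so both are ranked and there is no third step to list.

Most likely to fail, first: step 2, the proposed new step. The first α,β-desaturation of a long-chain alkyl aryl ketone is slower than that of a dihydrochalcone. Over-dehydrogenation along the chain (dienone formation) or chelation of Pd by the o-hydroxy ketone could lower the yield. The fallback uses known chemistry and sets out from 1. A Claisen condensation of 1 with commercial methyl palmitate (CCCCCCCCCCCCCCCC(=O)OC; NaH 4 equiv, THF, reflux) gives 1-(2,6-dihydroxyphenyl)octadecane-1,3-dione F1. Acid-catalysed cyclodehydration of this diketone (cat. H2SO4, AcOH, 100 °C) closes the same O1–C2 bond without any oxidation and comes back to the route at 7.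

Second: step 1. Competing phenoxide O-alkylation, α,α-dialkylation through proton exchange, or poor solubility of the trianion could erode the yield; excess 1 is used to bias towards monoalkylation and is easily separated from the lipophilic product. The fallback sets out from 1. A Kabbe condensation of 1 with commercial hexadecanal (CCCCCCCCCCCCCCCC=O; pyrrolidine, EtOH or toluene, 80–110 °C; aldol condensation through enone 5, then oxa-Michael closure) gives the racemic chromanone 6 directly, and here it is isolated. The fallback comes back to the route at 6, which is carried on to 7 under the step 2 conditions; for a chromanone this aerobic Pd dehydrogenation is known chemistry. This fallback makes no compound outside the list (entry F0). It is not the first choice because the aldehyde costs more and self-condenses under amine catalysis.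

**Further compounds**
F1 | step 2 | 1-(2,6-dihydroxyphenyl)octadecane-1,3-dione | CCCCCCCCCCCCCCCC(=O)CC(=O)c1c(O)cccc1O
F0 | step 1 | none | none
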